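**Strategy.** Everything rests on opening ring B across C6–C7 and C5–C10 (labdane numbering): an organocatalytic intramolecular Diels–Alder reaction of an acyclic trienal joins the C5=C6 enal to the C7=C8–C9=C10 diene through the C1–C4 tether, so one operation closes rings A and B and sets C5 and C10 (trans fusion) beside a C3–Br centre made earlier by enamine catalysis. It exploits the 1,4-relationship of C7 and C10 across C8–C9 in ring B. The C8=C9 alkene that the cycloaddition leaves is then used: allylic hydroxylation at C7 and an Ireland–Claisen rearrangement of the ester of a linalool-derived acid deliver the side chain to C9 and move the alkene to C7=C8.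

Key step: step 8

Remark on the chemistry: atoms are labelled with labdane numbering (C3 bears Br, C5/C10 are the ring fusion, C9 bears the C11–C16 chain, C13 is the carbinol). The target as drawn is 3R,5S,9S,10S,13R, so the C9 side chain is anti to the C10 methyl. In the two catalyst-controlled steps (2 and 8) the catalyst antipode is assumed to be the one that gives the configuration written.

**Step 1**
Reactants: 1 methyl 3,3-dimethylpent-4-enoate
Product: 2 3,3-dimethylpent-4-enal
Conditions: DIBAL-H (1.05 equiv), CH2Cl2, −78 °C; MeOH, then Rochelle salt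
Reagents that add atoms: none
Why: DIBAL-H partial reduction of a methyl ester at −78 °C should stop at the aldehyde because the aluminium hemiacetal collapses only on work-up, and the isolated vinyl group is not touched.

**Step 2**
Reactants: 2 3,3-dimethylpent-4-enal
Product: 4 (S)-2-bromo-3,3-dimethylpent-4-en-1-ol, via bromoaldehyde 3 (not isolated)
Conditions: (2R,5R)-2,5-diphenylpyrrolidine (20 mol%), 4,4-dibromo-2,6-di-tert-butylcyclohexa-2,5-dienone, PhCO2H (cat.), H2O, CH2Cl2–pentane, −40 → −24 °C; then NaBH4, MeOH, 0 °C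
Reagents that add atoms: 4,4-dibromo-2,6-di-tert-butylcyclohexa-2,5-dien-1-one, O=C1C(C(C)(C)C)=CC(Br)(Br)C=C1C(C)(C)C
Why: Organocatalytic enamine α-bromination sets C3, since the C2-symmetric pyrrolidine shields one enamine face, and the labile α-bromo aldehyde is reduced in the same flask by NaBH4 before it can racemise.

**Step 3**
Reactants: 4 (S)-2-bromo-3,3-dimethylpent-4-en-1-ol
Product: 5 (S)-2-bromo-3,3-dimethylpent-4-en-1-yl trifluoromethanesulfonate
Conditions: Tf2O, 2,6-lutidine, CH2Cl2, −78 °C
Reagents that add atoms: trifluoromethanesulfonic anhydride, O=S(=O)(OS(=O)(=O)C(F)(F)F)C(F)(F)F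
Why: O-Triflation of the primary alcohol with a non-nucleophilic base gives the one sulfonate reactive enough for SN2 at this β-branched carbon, and the C3–Br bond is not involved.

**Step 4**
Reactants: 5 (S)-2-bromo-3,3-dimethylpent-4-en-1-yl trifluoromethanesulfonate; 6 1-(trimethylsilyl)prop-1-yne
Product: 9 (R)-5-bromo-6,6-dimethyloct-7-en-1-yne, via lithiated silylpropyne 7 (not isolated), via silylalkyne 8 (not isolated)
Conditions: 6, n-BuLi, THF, −78 → −20 °C; then 5, −78 °C; then MeOH, K2CO3, 23 °C (one pot)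
Reagents that add atoms: none
Why: Propargylic lithiation and SN2 alkylation by the primary triflate form C1–C2 (the silyl group enforces propargyl over allenyl attack, the neopentyl-type secondary bromide is inert to SN2), then K2CO3/MeOH protodesilylates the alkyne; C3 is untouched and only its CIP descriptor changes to R.

**Step 5**
Reactants: 9 (R)-5-bromo-6,6-dimethyloct-7-en-1-yne
Product: 11 (1E,5R)-5-bromo-1-iodo-2,6,6-trimethylocta-1,7-diene, via vinylalane 10 (not isolated)
Conditions: Me3Al (2.5 equiv), Cp2ZrCl2 (20 mol%), H2O (1 equiv), CH2Cl2, −25 °C; then I2, THF, −25 → 0 °C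
Reagents that add atoms: trimethylaluminium, C[Al](C)C; iodine, II
Why: Negishi zirconium-catalysed carboalumination adds Me–Al syn across the terminal alkyne with methyl (C20) on the internal carbon, and iodinolysis with retention fixes the E geometry (C1 trans to the C9–I bond).

**Step 6**
Reactants: 11 (1E,5R)-5-bromo-1-iodo-2,6,6-trimethylocta-1,7-diene; 12 (E)-but-2-enal (crotonaldehyde)
Product: 13 (2E,5R,8E)-5-bromo-9-iodo-4,4,8-trimethylnona-2,8-dienal
Conditions: second-generation Ru benzylidene catalyst (Hoveyda–Grubbs type, 5 mol%), 12 (5 equiv), CH2Cl2, 40 °C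
Reagents that add atoms: none
Why: Olefin cross-metathesis of the hindered monosubstituted alkene with an enal should give the E-enal selectively, while the trisubstituted iodoalkene is too hindered to enter the cycle; this installs the dienophile-activating formyl group.

**Step 7**
Reactants: 13 (2E,5R,8E)-5-bromo-9-iodo-4,4,8-trimethylnona-2,8-dienal; 14 isopropenylboronic acid pinacol ester
Product: 15 (2E,5R,8E)-5-bromo-4,4,8,10-tetramethylundeca-2,8,10-trienal
Conditions: Pd(dppf)Cl2 (5 mol%), K3PO4, THF–H2O, 23 °C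
Reagents that add atoms: none
Why: Suzuki–Miyaura coupling of the alkenyl iodide proceeds with retention of the E double bond and completes the 2,4-dimethyl-1,3-diene; mild aqueous phosphate spares the enal and Pd(0) does not insert into the hindered secondary C–Br bond.

**Step 8 (key step)**
Reactants: 15 (2E,5R,8E)-5-bromo-4,4,8,10-tetramethylundeca-2,8,10-trienal
Product: 16 (1R,4aS,7R,8aS)-7-bromo-3,4a,8,8-tetramethyl-1,2,4a,5,6,7,8,8a-octahydronaphthalene-1-carbaldehyde
Conditions: (2R,5R)-5-benzyl-2-tert-butyl-3-methylimidazolidin-4-one·HClO4 (20 mol%), MeCN–H2O (98:2), 0.02 M, 5 → 23 °C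
Reagents that add atoms: none
Why: Iminium activation of the enal by the chiral secondary amine salt (a transient, catalyst-bound species) lowers its LUMO, so the C5=C6 dienophile adds across the tethered C7=C8–C9=C10 diene in a concerted, asynchronous [4+2] cycloaddition that forms C6–C7 and C5–C10 together, and hydrolysis returns the aldehyde and the catalyst. The closest known reaction type is the organocatalytic type-1 intramolecular Diels–Alder reaction of (2E,7E)-2,7,9-decatrienals to trans-fused octalin carbaldehydes. Ring B (C5–C6–C7–C8–C9–C10) closes as the cyclohexene of the [4+2] event and ring A (C10–C1–C2–C3–C4–C5) closes through the same C5–C10 bond via the four-carbon tether, with the tether anti (exo) and the iminium endo. C5 and C10 are set by the catalyst-shielded π-face of the iminium together with the endo transition state, the E-configured C9=C10 bond placing C20 anti to H5 (trans fusion); the transient C6 centre follows from the E enal, and the C3–Br centre can sit equatorial on the chair-like tether in this sense. The step needs endo over exo selectivity, one π-face relative to C3 and cyclisation in preference to diene dimerisation: the s-trans iminium geometry, catalyst control (the bias from C3 alone is weak) and high dilution should secure these.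

**Step 9**
Reactants: 16 (1R,4aS,7R,8aS)-7-bromo-3,4a,8,8-tetramethyl-1,2,4a,5,6,7,8,8a-octahydronaphthalene-1-carbaldehyde
Product: 17 (2R,4aS,8aS)-2-bromo-1,1,4a,6-tetramethyl-1,2,3,4,4a,7,8,8a-octahydronaphthalene
Conditions: RhCl(PPh3)3 (1.1 equiv), toluene, 110 °C
Reagents that add atoms: none
Why: Tsuji–Wilkinson decarbonylation (oxidative addition into the formyl C–H bond, CO de-insertion, C–H reductive elimination) removes the activating carbon so that C6 becomes CH2; the alkyl bromide and the trisubstituted alkene should be inert to Rh(I).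

**Step 10**
Reactants: 17 (2R,4aS,8aS)-2-bromo-1,1,4a,6-tetramethyl-1,2,3,4,4a,7,8,8a-octahydronaphthalene
Product: 18 (2S,4aS,7R,8aS)-7-bromo-3,4a,8,8-tetramethyl-1,2,4a,5,6,7,8,8a-octahydronaphthalen-2-ol
Conditions: SeO2 (0.5 equiv), t-BuOOH (2 equiv), CH2Cl2, 0 → 23 °C
Reagents that add atoms: selenium dioxide, O=[Se]=O; tert-butyl hydroperoxide, CC(C)(C)OO
Why: Selenium dioxide allylic hydroxylation (ene reaction at C9, then [2,3]-sigmatropic shift) should oxidise the ring CH2 next to the more substituted alkene carbon (C7) and, because the reagent engages the alkene face anti to the axial C10 methyl, deliver the C7–OH pseudoaxially on that face (cis to H5).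

**Step 11**
Reactants: 19 (R)-(−)-linalool
Product: 20 (R)-triethyl[(3,7-dimethylocta-1,6-dien-3-yl)oxy]silane
Conditions: TESOTf, 2,6-lutidine, CH2Cl2, 0 °C
Reagents that add atoms: triethylsilyl trifluoromethanesulfonate, CC[Si](CC)(CC)OS(=O)(=O)C(F)(F)F
Why: Silyl triflate silylation protects the tertiary allylic alcohol of the chiral-pool terpene, whose stereocentre becomes C13 and is not touched again.

**Step 12**
Reactants: 20 (R)-triethyl[(3,7-dimethylocta-1,6-dien-3-yl)oxy]silane
Product: 21 (R)-4-methyl-4-[(triethylsilyl)oxy]hex-5-enal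
Conditions: O3, CH2Cl2–MeOH, pyridine, −78 °C (dye end point); then Me2S, −78 → 23 °C
Reagents that add atoms: ozone, [O-][O+]=O
Why: Chemoselective ozonolysis: ozone titrated to a dye end point cleaves the electron-rich trisubstituted alkene much faster than the monosubstituted vinyl group next to the silyloxy carbon, and Me2S reduces the ozonide to the aldehyde.

**Step 13**
Reactants: 21 (R)-4-methyl-4-[(triethylsilyl)oxy]hex-5-enal
Product: 22 (R)-4-methyl-4-[(triethylsilyl)oxy]hex-5-enoic acid
Conditions: NaClO2, NaH2PO4, 2-methyl-2-butene, t-BuOH–H2O, 0 → 23 °C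
Reagents that add atoms: sodium chlorite, [Na+].[O-]Cl=O
Why: Pinnick oxidation converts the aldehyde into the acid under buffered conditions that leave the vinyl group (HOCl is scavenged) and the silyl ether intact.

**Step 14**
Reactants: 18 (2S,4aS,7R,8aS)-7-bromo-3,4a,8,8-tetramethyl-1,2,4a,5,6,7,8,8a-octahydronaphthalen-2-ol; 22 (R)-4-methyl-4-[(triethylsilyl)oxy]hex-5-enoic acid
Product: 23 (2S,4aS,7R,8aS)-7-bromo-3,4a,8,8-tetramethyl-1,2,4a,5,6,7,8,8a-octahydronaphthalen-2-yl (4R)-4-methyl-4-[(triethylsilyl)oxy]hex-5-enoate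
Conditions: EDC·HCl, DMAP, CH2Cl2, 0 → 23 °C
Reagents that add atoms: none
Why: Carbodiimide/DMAP (Steglich) esterification acylates the secondary allylic alcohol without ionising it, so the C7–O configuration is retained.

**Step 15**
Reactants: 23 (2S,4aS,7R,8aS)-7-bromo-3,4a,8,8-tetramethyl-1,2,4a,5,6,7,8,8a-octahydronaphthalen-2-yl (4R)-4-methyl-4-[(triethylsilyl)oxy]hex-5-enoate
Product: 25 (4R)-2-[(1S,4aS,6R,8aR)-6-bromo-2,5,5,8a-tetramethyl-1,4,4a,5,6,7,8,8a-octahydronaphthalen-1-yl]-4-methyl-4-[(triethylsilyl)oxy]hex-5-enoic acid (C2 epimers), via silyl ketene acetal 24 (not isolated)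
Conditions: LDA (commercial solution, 1.2 equiv), TMSCl–Et3N, THF, −78 °C; then 65 °C; aq. NH4Cl
Reagents that add atoms: none
Why: Ireland–Claisen rearrangement: the silyl ketene acetal undergoes a suprafacial [3,3] shift across the cyclohexenyl ester, forming C9–C11 on the face that carried the C7–O bond (1,3-chirality transfer, anti to the C10 methyl) and moving the alkene to C7=C8; the new C11 centre is inconsequential because its carboxyl is removed next (the 8aR descriptor reflects a CIP priority change only).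

**Step 16**
Reactants: 25 (4R)-2-[(1S,4aS,6R,8aR)-6-bromo-2,5,5,8a-tetramethyl-1,4,4a,5,6,7,8,8a-octahydronaphthalen-1-yl]-4-methyl-4-[(triethylsilyl)oxy]hex-5-enoic acid
Product: 27 triethyl{[(3R)-5-((1S,4aS,6R,8aS)-6-bromo-2,5,5,8a-tetramethyl-1,4,4a,5,6,7,8,8a-octahydronaphthalen-1-yl)-3-methylpent-1-en-3-yl]oxy}silane, via Barton ester 26 (not isolated)
Conditions: 1-hydroxypyridine-2(1H)-thione, EDC·HCl, DMAP (cat.), CH2Cl2, dark, 23 °C; then t-BuSH (10 equiv), hν (tungsten lamp), 23 °C
Reagents that add atoms: none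
Why: Barton reductive decarboxylation: the thiohydroxamate ester fragments under light to the C11 radical, which is reduced by tert-butyl thiol in a tin-free chain that leaves the C–Br bond intact and, at high thiol concentration, should outrun homoallyl radical rearrangement.

**Step 17**
Reactants: 27 triethyl{[(3R)-5-((1S,4aS,6R,8aS)-6-bromo-2,5,5,8a-tetramethyl-1,4,4a,5,6,7,8,8a-octahydronaphthalen-1-yl)-3-methylpent-1-en-3-yl]oxy}silane
Product: 28 (3R)-5-[(1S,4aS,6R,8aS)-6-bromo-2,5,5,8a-tetramethyl-1,4,4a,5,6,7,8,8a-octahydronaphthalen-1-yl]-3-methylpent-1-en-3-ol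
Conditions: TBAF, THF, 23 °C
Reagents that add atoms: none
Why: Fluoride-induced Si–O cleavage liberates the tertiary allylic alcohol; the equatorial ring bromide has no antiperiplanar hydrogen and should not eliminate.

**Compound list**
1 | methyl 3,3-dimethylpent-4-enoate | C=CC(C)(C)CC(=O)OC | starting material
2 | 3,3-dimethylpent-4-enal | C=CC(C)(C)CC=O | intermediate
3 | (S)-2-bromo-3,3-dimethylpent-4-enal | C=CC(C)(C)[C@H](Br)C=O | intermediate
4 | (S)-2-bromo-3,3-dimethylpent-4-en-1-ol | C=CC(C)(C)[C@H](Br)CO | intermediate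
5 | (S)-2-bromo-3,3-dimethylpent-4-en-1-yl trifluoromethanesulfonate | C=CC(C)(C)[C@H](Br)COS(=O)(=O)C(F)(F)F | intermediate
6 | 1-(trimethylsilyl)prop-1-yne | CC#C[Si](C)(C)C | starting material
7 | 3-lithio-1-(trimethylsilyl)prop-1-yne | [Li]CC#C[Si](C)(C)C | intermediate
8 | (R)-(5-bromo-6,6-dimethyloct-7-en-1-yn-1-yl)trimethylsilane | C=CC(C)(C)[C@H](Br)CCC#C[Si](C)(C)C | intermediate
9 | (R)-5-bromo-6,6-dimethyloct-7-en-1-yne | C=CC(C)(C)[C@H](Br)CCC#C | intermediate
10 | dimethyl[(1E,5R)-5-bromo-2,6,6-trimethylocta-1,7-dien-1-yl]alumane | C=CC(C)(C)[C@H](Br)CC/C(C)=C/[Al](C)C | intermediate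
11 | (1E,5R)-5-bromo-1-iodo-2,6,6-trimethylocta-1,7-diene | C=CC(C)(C)[C@H](Br)CC/C(C)=C/I | intermediate
12 | (E)-but-2-enal (crotonaldehyde) | C/C=C/C=O | starting material
13 | (2E,5R,8E)-5-bromo-9-iodo-4,4,8-trimethylnona-2,8-dienal | O=C/C=C/C(C)(C)[C@H](Br)CC/C(C)=C/I | intermediate
14 | isopropenylboronic acid pinacol ester | CC(=C)B1OC(C)(C)C(C)(C)O1 | starting material
15 | (2E,5R,8E)-5-bromo-4,4,8,10-tetramethylundeca-2,8,10-trienal | O=C/C=C/C(C)(C)[C@H](Br)CC/C(C)=C/C(C)=C | intermediate
16 | (1R,4aS,7R,8aS)-7-bromo-3,4a,8,8-tetramethyl-1,2,4a,5,6,7,8,8a-octahydronaphthalene-1-carbaldehyde | C1=C(C)C[C@@H](C=O)[C@@H]2C(C)(C)[C@H](Br)CC[C@]21C | intermediate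
17 | (2R,4aS,8aS)-2-bromo-1,1,4a,6-tetramethyl-1,2,3,4,4a,7,8,8a-octahydronaphthalene | C1=C(C)CC[C@@H]2C(C)(C)[C@H](Br)CC[C@]21C | intermediate
18 | (2S,4aS,7R,8aS)-7-bromo-3,4a,8,8-tetramethyl-1,2,4a,5,6,7,8,8a-octahydronaphthalen-2-ol | C1=C(C)[C@@H](O)C[C@@H]2C(C)(C)[C@H](Br)CC[C@]21C | intermediate
19 | (R)-(−)-linalool, (R)-3,7-dimethylocta-1,6-dien-3-ol | C=C[C@](C)(O)CCC=C(C)C | starting material
20 | (R)-triethyl[(3,7-dimethylocta-1,6-dien-3-yl)oxy]silane | C=C[C@](C)(O[Si](CC)(CC)CC)CCC=C(C)C | intermediate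
21 | (R)-4-methyl-4-[(triethylsilyl)oxy]hex-5-enal | C=C[C@](C)(O[Si](CC)(CC)CC)CCC=O | intermediate
22 | (R)-4-methyl-4-[(triethylsilyl)oxy]hex-5-enoic acid | C=C[C@](C)(O[Si](CC)(CC)CC)CCC(=O)O | intermediate
23 | (2S,4aS,7R,8aS)-7-bromo-3,4a,8,8-tetramethyl-1,2,4a,5,6,7,8,8a-octahydronaphthalen-2-yl (4R)-4-methyl-4-[(triethylsilyl)oxy]hex-5-enoate | C1=C(C)[C@@H](OC(=O)CC[C@@](C)(O[Si](CC)(CC)CC)C=C)C[C@@H]2C(C)(C)[C@H](Br)CC[C@]21C | intermediate
24 | O-trimethylsilyl ketene acetal of ester 23 (enolised at the hexenoate C2; ring and C4 configured as in 23) | C1=C(C)[C@@H](OC(O[Si](C)(C)C)=CC[C@@](C)(O[Si](CC)(CC)CC)C=C)C[C@@H]2C(C)(C)[C@H](Br)CC[C@]21C | intermediate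
25 | (4R)-2-[(1S,4aS,6R,8aR)-6-bromo-2,5,5,8a-tetramethyl-1,4,4a,5,6,7,8,8a-octahydronaphthalen-1-yl]-4-methyl-4-[(triethylsilyl)oxy]hex-5-enoic acid (C2 epimers) | OC(=O)C(C[C@@](C)(O[Si](CC)(CC)CC)C=C)[C@H]1C(C)=CC[C@@H]2C(C)(C)[C@H](Br)CC[C@]21C | intermediate
26 | 2-thioxopyridin-1(2H)-yl ester (Barton ester) of acid 25 | O=C(ON1C=CC=CC1=S)C(C[C@@](C)(O[Si](CC)(CC)CC)C=C)[C@H]1C(C)=CC[C@@H]2C(C)(C)[C@H](Br)CC[C@]21C | intermediate
27 | triethyl{[(3R)-5-((1S,4aS,6R,8aS)-6-bromo-2,5,5,8a-tetramethyl-1,4,4a,5,6,7,8,8a-octahydronaphthalen-1-yl)-3-methylpent-1-en-3-yl]oxy}silane | C=C[C@](C)(O[Si](CC)(CC)CC)CC[C@H]1C(C)=CC[C@@H]2C(C)(C)[C@H](Br)CC[C@]21C | intermediate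
28 | (3R)-5-[(1S,4aS,6R,8aS)-6-bromo-2,5,5,8a-tetramethyl-1,4,4a,5,6,7,8,8a-octahydronaphthalen-1-yl]-3-methylpent-1-en-3-ol (CNP0210577.1) | C=C[C@](C)(O)CC[C@H]1C(C)=CC[C@@H]2C(C)(C)[C@H](Br)CC[C@]21C | target

**Totals.** Total step count: 17. Longest linear sequence: 14 steps (steps 1–10, then 14–17); steps 11–13 form the side-chain branch.

**Steps most likely to fail and their fallbacks**

1. Step 8. The iminium may activate the enal too weakly for a cycloaddition that must join the neopentyl C5 to the fully substituted C10 terminus, so that slow turnover, diene isomerisation or oligomerisation win, or endo and facial control may erode. The fallback sets out from 15 and comes back at 17. Pinnick oxidation of 15 would give (2E,5R,8E)-5-bromo-4,4,8,10-tetramethylundeca-2,8,10-trienoic acid F1. Acylation of (R)-4-benzyl-2-oxazolidinone with it (PivCl, Et3N, LiCl) would give the N-enoyl oxazolidinone F2. Me2AlCl (CH2Cl2, −30 °C) should then drive the auxiliary-controlled, strongly Lewis-acid-activated intramolecular Diels–Alder reaction to the bicyclic imide F3. LiOOH would cleave the auxiliary to the octalin carboxylic acid F4, and Barton reductive decarboxylation (as in step 16) would give 17.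

2. Step 4. The basic propargyllithium may eliminate the β-bromo triflate (loss of the C3 centre) or react through its allenyl terminus instead of substituting. The fallback sets out from 5 and comes back at 9. The soft sodium salt of dimethyl malonate would displace the triflate to give dimethyl 2-[(2R)-2-bromo-3,3-dimethylpent-4-en-1-yl]propanedioate F5. Krapcho dealkoxycarbonylation (LiCl, wet DMSO, 130 °C) would give methyl (4R)-4-bromo-5,5-dimethylhept-6-enoate F6, and DIBAL-H at −78 °C would give (4R)-4-bromo-5,5-dimethylhept-6-enal F7. Ohira–Bestmann homologation (dimethyl (1-diazo-2-oxopropyl)phosphonate, K2CO3, MeOH) would then give 9.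

3. Step 10. The ene/[2,3] sequence may show poor site selectivity (C17 methyl against C7), poor facial selectivity, or over-oxidation. The fallback sets out from 17 and comes back at 18. Allylic oxidation to the ketone level (CrO3·3,5-dimethylpyrazole, or Rh2(cap)4/t-BuOOH) would give (4aS,7R,8aS)-7-bromo-3,4a,8,8-tetramethyl-4a,5,6,7,8,8a-hexahydronaphthalen-2(1H)-one F8. Corey–Bakshi–Shibata reduction (Me-CBS antipode chosen for hydride delivery to the face syn to the C10 methyl, catecholborane, −78 °C) would give 18 under reagent control.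

**Further compounds**
F1 | step 8 | (2E,5R,8E)-5-bromo-4,4,8,10-tetramethylundeca-2,8,10-trienoic acid | OC(=O)/C=C/C(C)(C)[C@H](Br)CC/C(C)=C/C(C)=C
F2 | step 8 | (R)-4-benzyl-3-[(2E,5R,8E)-5-bromo-4,4,8,10-tetramethylundeca-2,8,10-trienoyl]oxazolidin-2-one | O=C1OC[C@@H](Cc2ccccc2)N1C(=O)/C=C/C(C)(C)[C@H](Br)CC/C(C)=C/C(C)=C
F3 | step 8 | (R)-4-benzyl-3-{[(1R,4aS,7R,8aS)-7-bromo-3,4a,8,8-tetramethyl-1,2,4a,5,6,7,8,8a-octahydronaphthalen-1-yl]carbonyl}oxazolidin-2-one | C1=C(C)C[C@@H](C(=O)N3[C@H](Cc4ccccc4)COC3=O)[C@@H]2C(C)(C)[C@H](Br)CC[C@]21C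
F4 | step 8 | (1R,4aS,7R,8aS)-7-bromo-3,4a,8,8-tetramethyl-1,2,4a,5,6,7,8,8a-octahydronaphthalene-1-carboxylic acid | C1=C(C)C[C@@H](C(=O)O)[C@@H]2C(C)(C)[C@H](Br)CC[C@]21C
F5 | step 4 | dimethyl 2-[(2R)-2-bromo-3,3-dimethylpent-4-en-1-yl]propanedioate | C=CC(C)(C)[C@H](Br)CC(C(=O)OC)C(=O)OC
F6 | step 4 | methyl (4R)-4-bromo-5,5-dimethylhept-6-enoate | C=CC(C)(C)[C@H](Br)CCC(=O)OC
F7 | step 4 | (4R)-4-bromo-5,5-dimethylhept-6-enal | C=CC(C)(C)[C@H](Br)CCC=O
F8 | step 10 | (4aS,7R,8aS)-7-bromo-3,4a,8,8-tetramethyl-4a,5,6,7,8,8a-hexahydronaphthalen-2(1H)-one | C1=C(C)C(=O)C[C@@H]2C(C)(C)[C@H](Br)CC[C@]21C
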